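Barbatolic acid is disconnected at its benzylic ester into orsellinic acid (ring A) and a ring B hydroxymethyl acid; both formyl groups are added last. Ring B has its carboxyl on C1, an oxygen on C2 and the oxymethyl carbon on C6. The key step exploits this contiguous C2–O/C1/C6 array: a C1–C6 aryne, polarised by the C2 ether, takes a silylmethyl Grignard reagent at C6, and the resulting C1 arylmagnesium is carboxylated, so the C6–CH2 and C1–CO2H bonds form in one flask. The aryne precursor is 1,2-dibromo-3,5-bis(methoxymethoxy)benzene, made in two steps from 5-bromoresorcinol; the silicon is later exchanged for oxygen.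

Key step: step 4

Remark: both rings are numbered from the carboxyl-bearing carbon (C1), with oxygens on C2 and C4, the formyl site at C3 and the methyl or oxymethyl carbon on C6; organomagnesium species 5, 7 and 9 are drawn as monomeric chlorides although they are solvated aggregates in THF.

**Step 1**
Reactants: 1 5-bromoresorcinol
Product: 2 1-bromo-3,5-bis(methoxymethoxy)benzene
Conditions: NaH (2.4 equiv), MOMCl (2.4 equiv), DMF, 0 °C → rt
Reagents that add atoms: chloromethyl methyl ether, COCCl
Why: Williamson etherification of both sodium phenoxides by the reactive α-chloro ether should proceed cleanly and gives ethers that tolerate organomagnesium reagents.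

**Step 2**
Reactants: 2 1-bromo-3,5-bis(methoxymethoxy)benzene
Product: 3 1,2-dibromo-3,5-bis(methoxymethoxy)benzene
Conditions: NBS (1.05 equiv), MeCN, 0 °C → rt, dark
Reagents that add atoms: N-bromosuccinimide, O=C1CCC(=O)N1Br
Why: Electrophilic aromatic bromination under neutral conditions should occur para to one ether and ortho to the other, next to the bromine, and the two such positions are equivalent by symmetry, so a single dibromide is expected.

**Step 3**
Reactants: 4 (chloromethyl)isopropoxydimethylsilane
Product: 5 (isopropoxydimethylsilyl)methylmagnesium chloride (titrated THF solution)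
Conditions: Mg turnings, BrCH2CH2Br (cat.), THF, rt → reflux
Reagents that add atoms: magnesium, [Mg]
Why: Grignard formation by magnesium insertion into the primary C–Cl bond is the standard preparation of this hydroxymethyl anion equivalent, and the hindered isopropoxy group protects silicon from attack by the reagent.

**Step 4**
Reactants: 3 1,2-dibromo-3,5-bis(methoxymethoxy)benzene; 5 (isopropoxydimethylsilyl)methylmagnesium chloride; 6 carbon dioxide
Product: 10 2-[(isopropoxydimethylsilyl)methyl]-4,6-bis(methoxymethoxy)benzoic acid, via bromoarylmagnesium chloride 7 (not isolated), via 3,5-bis(methoxymethoxy)benzyne 8 (not isolated), via arylmagnesium chloride 9 (not isolated)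
Conditions: iPrMgCl·LiCl (1.05 equiv), THF, −20 °C, 1 h; then 5 (3 equiv), −20 → 45 °C; then CO2 (dry gas), −20 °C → rt; cold dilute HCl to pH 4, crude acid used at once
Reagents that add atoms: none
Why: Bromine–magnesium exchange with iPrMgCl·LiCl (at either bromine, most likely the one flanked by the ether) gives ortho-bromoarylmagnesium 7, which on warming loses MgBrCl to aryne 8 in the presence of an excess of 5. The ring B C2 ether oxygen beside the triple bond withdraws inductively and distorts it, so the carbon nucleophile of 5 attacks the distal carbon C6 and the charge develops on C1, where the adjacent oxygen stabilises it and chelates magnesium in arylmagnesium 9. Carboxylation of 9 with CO2 then sets the C1 carboxyl, so the C6–CH2 and C1–CO2H bonds form in one flask; no ring is closed and no stereocentre is created. The closest known reaction type is the three-component coupling of 3-alkoxyarynes with Grignard reagents and electrophiles, with the aryne released by loss of magnesium halide from an ortho-haloaryl Grignard reagent. The step needs regioselectivity (nucleophile at C6, electrophile at C1), which the C2 alkoxy group secures, and preference for 5 over 7 or isopropylmagnesium as the aryne partner, which complete exchange before warming and the excess of 5 secure.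

**Step 5**
Reactants: 10 2-[(isopropoxydimethylsilyl)methyl]-4,6-bis(methoxymethoxy)benzoic acid
Product: 11 tert-butyl 2-[(isopropoxydimethylsilyl)methyl]-4,6-bis(methoxymethoxy)benzoate
Conditions: O-tert-butyl-N,N′-diisopropylisourea (3 equiv), CH2Cl2, rt
Reagents that add atoms: O-tert-butyl-N,N′-diisopropylisourea, CC(C)NC(=NC(C)C)OC(C)(C)C
Why: O-alkylisourea esterification alkylates the carboxylate oxygen after proton transfer, so the two ortho substituents do not hinder it, the acetals and the alkoxysilane are left alone, and the bulky ester is the one least prone to later lactonisation.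

**Step 6**
Reactants: 11 tert-butyl 2-[(isopropoxydimethylsilyl)methyl]-4,6-bis(methoxymethoxy)benzoate
Product: 12 tert-butyl 2-(hydroxymethyl)-4,6-bis(methoxymethoxy)benzoate
Conditions: 30% aq. H2O2, KF, KHCO3, THF/MeOH (1:1), 0 °C → rt; aq. Na2S2O3, pH 7 buffer; used at once
Reagents that add atoms: hydrogen peroxide, OO
Why: In the Tamao oxidation fluoride activates the alkoxysilane, hydroperoxide adds to silicon and the benzyl group migrates from silicon to oxygen, while the tert-butyl ester should resist closure to the phthalide during a short, cold, weakly basic exposure.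

**Step 7**
Reactants: 12 tert-butyl 2-(hydroxymethyl)-4,6-bis(methoxymethoxy)benzoate; 13 orsellinic acid (2,4-dihydroxy-6-methylbenzoic acid)
Product: 14 tert-butyl 2-{[(2,4-dihydroxy-6-methylbenzoyl)oxy]methyl}-4,6-bis(methoxymethoxy)benzoate
Conditions: P(3-ClC6H4)3, DIAD, THF/toluene, 0 °C → rt
Reagents that add atoms: none
Why: Mitsunobu esterification activates the unhindered benzylic alcohol and lets the carboxylate of 13 displace at CH2, so the hindered carbonyl of 13 is never attacked, and the weakly basic betaine from the electron-poor phosphine should deprotonate only the carboxylic acid and leave both phenols free.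

**Step 8**
Reactants: 14 tert-butyl 2-{[(2,4-dihydroxy-6-methylbenzoyl)oxy]methyl}-4,6-bis(methoxymethoxy)benzoate
Product: 15 2-{[(2,4-dihydroxy-6-methylbenzoyl)oxy]methyl}-4,6-dihydroxybenzoic acid
Conditions: TFA/CH2Cl2 (1:3), Et3SiH, 0 °C → rt
Reagents that add atoms: none
Why: Acidolysis cleaves both methoxymethyl acetals and the tert-butyl ester in one operation, the silane reduces the methoxymethyl cations before they can alkylate the resorcinol rings, and the benzylic ester should survive because its CH2 is meta to both ring B oxygens and cannot ionise.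

**Step 9**
Reactants: 15 2-{[(2,4-dihydroxy-6-methylbenzoyl)oxy]methyl}-4,6-dihydroxybenzoic acid
Product: 16 allyl 2-{[(2,4-dihydroxy-6-methylbenzoyl)oxy]methyl}-4,6-dihydroxybenzoate
Conditions: allyl bromide (3 equiv), KHCO3 (1.2 equiv), DMF, rt
Reagents that add atoms: allyl bromide, C=CCBr
Why: SN2 alkylation of the carboxylate, the only group acidic enough for bicarbonate, re-masks the acid as an ester that tolerates TiCl4 (a tert-butyl ester would be stripped and the free acid would invite ipso attack), and the excess of allyl bromide traps the carboxylate before it can displace the neighbouring acyloxy group.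

**Step 10**
Reactants: 16 allyl 2-{[(2,4-dihydroxy-6-methylbenzoyl)oxy]methyl}-4,6-dihydroxybenzoate
Product: 18 allyl 3-formyl-6-{[(3-formyl-2,4-dihydroxy-6-methylbenzoyl)oxy]methyl}-2,4-dihydroxybenzoate, via bis-α-chloro ether 17 (not isolated)
Conditions: TiCl4 (8 equiv), Cl2CHOMe (4 equiv), CH2Cl2, −20 → 0 °C; then 1 M aq. HCl, rt
Reagents that add atoms: dichloromethyl methyl ether, COC(Cl)Cl; water, O
Why: In the Rieche formylation tetravalent titanium bridges the C2 phenoxide and the neighbouring ester carbonyl in each ring and delivers the chloro(methoxy)methyl cation to C3, the only free carbon ortho to that oxygen, after which aqueous acid hydrolyses 17 to the dialdehyde and each formyl group deactivates its ring against a second attack.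

**Step 11**
Reactants: 18 allyl 3-formyl-6-{[(3-formyl-2,4-dihydroxy-6-methylbenzoyl)oxy]methyl}-2,4-dihydroxybenzoate
Product: 19 barbatolic acid (3-formyl-6-{[(3-formyl-2,4-dihydroxy-6-methylbenzoyl)oxy]methyl}-2,4-dihydroxybenzoic acid)
Conditions: Pd(PPh3)4 (5 mol %), sodium p-toluenesulfinate (1.5 equiv), THF/MeOH, rt, short reaction time; then dilute HCl to pH 2
Reagents that add atoms: none
Why: Tsuji–Trost deallylation by zerovalent palladium ionises only the allyl ester, the π-allyl complex is captured by the sulfinate (a scavenger that cannot condense with the aldehydes), and the benzylic ester, the phenols and the formyl groups should be untouched.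

**Compound list**

1 | 5-bromoresorcinol | Oc1cc(O)cc(Br)c1 | starting material
2 | 1-bromo-3,5-bis(methoxymethoxy)benzene | COCOc1cc(Br)cc(OCOC)c1 | intermediate
3 | 1,2-dibromo-3,5-bis(methoxymethoxy)benzene | COCOc1cc(OCOC)c(Br)c(Br)c1 | intermediate
4 | (chloromethyl)isopropoxydimethylsilane | CC(C)O[Si](C)(C)CCl | starting material
5 | (isopropoxydimethylsilyl)methylmagnesium chloride | CC(C)O[Si](C)(C)C[Mg]Cl | intermediate
6 | carbon dioxide | O=C=O | starting material
7 | 2-bromo-4,6-bis(methoxymethoxy)phenylmagnesium chloride (not isolated) | COCOc1cc(OCOC)c([Mg]Cl)c(Br)c1 | intermediate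
8 | 3,5-bis(methoxymethoxy)benzyne (not isolated) | COCOC1=CC(OCOC)=CC#C1 | intermediate
9 | 2-[(isopropoxydimethylsilyl)methyl]-4,6-bis(methoxymethoxy)phenylmagnesium chloride (not isolated) | COCOc1cc(OCOC)c([Mg]Cl)c(C[Si](C)(C)OC(C)C)c1 | intermediate
10 | 2-[(isopropoxydimethylsilyl)methyl]-4,6-bis(methoxymethoxy)benzoic acid | COCOc1cc(OCOC)c(C(=O)O)c(C[Si](C)(C)OC(C)C)c1 | intermediate
11 | tert-butyl 2-[(isopropoxydimethylsilyl)methyl]-4,6-bis(methoxymethoxy)benzoate | COCOc1cc(OCOC)c(C(=O)OC(C)(C)C)c(C[Si](C)(C)OC(C)C)c1 | intermediate
12 | tert-butyl 2-(hydroxymethyl)-4,6-bis(methoxymethoxy)benzoate | COCOc1cc(OCOC)c(C(=O)OC(C)(C)C)c(CO)c1 | intermediate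
13 | orsellinic acid (2,4-dihydroxy-6-methylbenzoic acid) | Cc1cc(O)cc(O)c1C(=O)O | starting material
14 | tert-butyl 2-{[(2,4-dihydroxy-6-methylbenzoyl)oxy]methyl}-4,6-bis(methoxymethoxy)benzoate | Cc1cc(O)cc(O)c1C(=O)OCc1cc(OCOC)cc(OCOC)c1C(=O)OC(C)(C)C | intermediate
15 | 2-{[(2,4-dihydroxy-6-methylbenzoyl)oxy]methyl}-4,6-dihydroxybenzoic acid | Cc1cc(O)cc(O)c1C(=O)OCc1cc(O)cc(O)c1C(=O)O | intermediate
16 | allyl 2-{[(2,4-dihydroxy-6-methylbenzoyl)oxy]methyl}-4,6-dihydroxybenzoate | Cc1cc(O)cc(O)c1C(=O)OCc1cc(O)cc(O)c1C(=O)OCC=C | intermediate
17 | bis-α-chloro ether: compound 16 carrying a chloro(methoxy)methyl group on C3 of each ring (not isolated; two unassigned stereocentres, lost on hydrolysis) | Cc1cc(O)c(C(Cl)OC)c(O)c1C(=O)OCc1cc(O)c(C(Cl)OC)c(O)c1C(=O)OCC=C | intermediate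
18 | allyl 3-formyl-6-{[(3-formyl-2,4-dihydroxy-6-methylbenzoyl)oxy]methyl}-2,4-dihydroxybenzoate | Cc1cc(O)c(C=O)c(O)c1C(=O)OCc1cc(O)c(C=O)c(O)c1C(=O)OCC=C | intermediate
19 | barbatolic acid | Cc1cc(O)c(C=O)c(O)c1C(=O)OCc1cc(O)c(C=O)c(O)c1C(=O)O | target

Total step count: 11. Longest linear sequence: 10 steps (steps 1, 2 and 4 to 11, from 5-bromoresorcinol).

**Steps most likely to fail**

Step 4. Loss of MgBrCl from 7 may be slow at temperatures the reagents tolerate, and 7 or 9 may add to aryne 8 in competition with 5, which would drain material into biaryls; attack of an organomagnesium species at the alkoxysilane is a further drain. The fallback makes the two bonds in separate operations without an aryne. It sets out from 3: the same exchange with iPrMgCl·LiCl at −20 °C, expected at the bromine flanked by the ether oxygen through chelation and induction, would be followed by carboxylation in the cold, before any elimination, to give 2-bromo-4,6-bis(methoxymethoxy)benzoic acid F1. Esterification as in step 5 would give tert-butyl 2-bromo-4,6-bis(methoxymethoxy)benzoate F2, and a Kumada coupling of F2 with 5 (PdCl2(dppf), THF, 40 °C) would deliver 11, where the route is rejoined.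

Step 6. In the basic fluoride medium the freed benzylic hydroxyl may close onto the neighbouring ester with loss of tert-butanol, and fluoride may cleave the ester-activated benzyl–silicon bond by protodesilylation instead of oxidation. The fallback oxidises while the carboxyl is a non-electrophilic carboxylate and masks the alcohol before the ester is made. It sets out from 10: Tamao oxidation of its potassium salt (KHCO3, KF, H2O2) would give potassium 2-(hydroxymethyl)-4,6-bis(methoxymethoxy)benzoate F3, which is not acidified. Silylation (TBSCl, imidazole, DMF) would give tert-butyldimethylsilyl 2-{[(tert-butyldimethylsilyl)oxy]methyl}-4,6-bis(methoxymethoxy)benzoate F4, whose silyl ester would be cleaved by K2CO3 in aqueous methanol to 2-{[(tert-butyldimethylsilyl)oxy]methyl}-4,6-bis(methoxymethoxy)benzoic acid F5. Esterification as in step 5 would give tert-butyl 2-{[(tert-butyldimethylsilyl)oxy]methyl}-4,6-bis(methoxymethoxy)benzoate F6, and HF·pyridine in THF at 0 °C, an acidic medium in which closure is not base-driven, would release 12 for immediate use in step 7.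

Step 10. The second formylation may stall or go astray once one ring is formylated and the titanium is tied up, and the strong Lewis acid may cleave the benzylic ester. The fallback is a base-mediated ortho-formylation through magnesium phenoxides (Casnati–Skattebøl conditions: MgCl2, Et3N, paraformaldehyde, MeCN, reflux). It sets out from 16: magnesium held between the C2 phenoxide and the ester carbonyl would deliver formaldehyde to C3 of each ring to give allyl 2,4-dihydroxy-3-(hydroxymethyl)-6-({[2,4-dihydroxy-3-(hydroxymethyl)-6-methylbenzoyl]oxy}methyl)benzoate F7. F7 would be oxidised in the same flask by hydride transfer to further formaldehyde, rejoining the route at 18.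

**Further compounds**

F1 | step 4 | 2-bromo-4,6-bis(methoxymethoxy)benzoic acid | COCOc1cc(OCOC)c(C(=O)O)c(Br)c1
F2 | step 4 | tert-butyl 2-bromo-4,6-bis(methoxymethoxy)benzoate | COCOc1cc(OCOC)c(C(=O)OC(C)(C)C)c(Br)c1
F3 | step 6 | potassium 2-(hydroxymethyl)-4,6-bis(methoxymethoxy)benzoate | COCOc1cc(OCOC)c(C(=O)[O-])c(CO)c1.[K+]
F4 | step 6 | tert-butyldimethylsilyl 2-{[(tert-butyldimethylsilyl)oxy]methyl}-4,6-bis(methoxymethoxy)benzoate | COCOc1cc(OCOC)c(C(=O)O[Si](C)(C)C(C)(C)C)c(CO[Si](C)(C)C(C)(C)C)c1
F5 | step 6 | 2-{[(tert-butyldimethylsilyl)oxy]methyl}-4,6-bis(methoxymethoxy)benzoic acid | COCOc1cc(OCOC)c(C(=O)O)c(CO[Si](C)(C)C(C)(C)C)c1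
F6 | step 6 | tert-butyl 2-{[(tert-butyldimethylsilyl)oxy]methyl}-4,6-bis(methoxymethoxy)benzoate | COCOc1cc(OCOC)c(C(=O)OC(C)(C)C)c(CO[Si](C)(C)C(C)(C)C)c1
F7 | step 10 | allyl 2,4-dihydroxy-3-(hydroxymethyl)-6-({[2,4-dihydroxy-3-(hydroxymethyl)-6-methylbenzoyl]oxy}methyl)benzoate | Cc1cc(O)c(CO)c(O)c1C(=O)OCc1cc(O)c(CO)c(O)c1C(=O)OCC=C
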